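The numbers in the tables stem from a simulated flask from invented constants, and the scatter is random.

The north-east run still holds 35.5% of its Q at 25.0 h, yet its G has crept only from 43.2% to 49.1% over the last 13.0 h, so something other than Q is running down. We want the order of the new flasks by G at their common time.

| flask | Q | D | X | remark | time |
|---|---|---|---|---|---|
| north-east | 0.24 M | 0.252 M | 0.043 M | run made earlier |  |
| west | 0.24 M | 0.252 M | 0.055 M | run made earlier |  |
| south-west | 0.24 M | 0.252 M | 0.075 M | run made earlier |  |
| south-east | 0.24 M | 0.33 M | 0.072 M | run made earlier |  |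
| red | 0.50 M | 0.150 M | 0.0720 M |  | 50 h |
| teal | 0.24 M | 0.120 M | 0.0400 M |  | 50 h |
| grey | 0.40 M | 0.150 M | 0.0720 M |  | 50 h |
| ochre | 0.15 M | 0.252 M | 0.0720 M |  | 50 h |
| violet | 0.24 M | 0.252 M | 0.0720 M |  | 50 h |
| amber | 0.12 M | 1.00 M | 0.0400 M |  | 50 h |

- north-east (time / h: G / %, Q / %): 2.00: 19.4, 77.0; 4.00: 30.1, 66.2; 8.00: 38.8, 54.0; 12.0: 43.2, 45.7; 25.0: 49.1, 35.5
- west (time / h: G / %, Q / %): 5.00: 29.6, 58.9; 10.0: 40.6, 45.0; 15.0: 44.4, 37.4; 20.0: 48.7, 35.5; 25.0: 50.3, 32.7
- south-west (time / h: G / %, Q / %): 5.00: 32.3, 56.9; 10.0: 41.1, 41.8; 15.0: 43.5, 33.6; 20.0: 46.5, 28.7; 25.0: 47.5, 27.6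
- south-east (time / h: G / %, Q / %): 2.00: 23.6, 72.7; 4.00: 34.9, 54.5; 8.00: 47.2, 38.9; 12.0: 53.5, 28.5; 25.0: 59.2, 17.3

(standard deviation of a reading: 1 percentage point)

- the earlier runs were read with a standard deviation of 1 percentage point

1. all flasks from highest to lowest amount of G, in percent of the Q charged, at 50 h (red / teal / grey / ochre / violet / amber)
2. the amount of G, in percent of the Q charged of the flask you put first, at 50 h
3. the amount of G, in percent of the Q charged of the flask you put last, at 50 h

We build the flask one process at a time and count what is left, not what is made. First the main step, Q + D giving G one for one: in the north-east run the charged D, 0.252 M, covers the charged Q, 0.24 M, and this count shows no stall. The readings disagree. Charged D per G at the last reading is 2.14 in the north-east run and 2.09 in the west run.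

So we add a second process: each G costs two D. The fraction of D left then reaches zero at a G set by the charges. For red, 15.0% is the charged c_D divided by two and by the charged c_Q, the D ceiling: D as limiting reagent, counted at two per G. Grey gets 18.7%, teal 25.0%, violet 52.5%.

Third comes X. Q lost beyond G in the north-east run reads 0.0370 M against 0.043 M of X charged, so X takes Q one for one. At the first reading, G over that gap is 5.39 and charged D over X is 5.86, so we read the two steps as about equally fast. D then falls two per turn, and the fraction of D left is the square of the fraction x of X left.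

The ceiling plus X's charge, over Q, is 29.4% in red and 82.5% in violet, so Q outlasts D there and we take the ceiling as G. It is 132% in ochre and 450% in amber, so there Q goes first, and G, which is half the D spent, plus the X spent must sum to the charged Q. Ochre gives x = 0.394 and G 70.9%. Amber gives x = 0.877 and G 95.9%. Our order is amber, ochre, violet, teal, grey, red.

The forecast, reasoning that “G stalls well before Q runs out”, gave amber > violet > ochre > teal > grey > red, from 63% down to 14%, which differs from ours in the places of ochre and violet and in the value for amber.

The flasks give amber > ochre > violet > teal > grey > red, from 95.4% in amber to 15.8% in red.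

    Q + D → Z + G (k = 1.40 × 10⁻⁴ L mol⁻¹ s⁻¹)
    Q + X → J (k = 1.60 × 10⁻⁴ L mol⁻¹ s⁻¹)
    D + Z ⇌ L, settled at all times (K = 28000 L mol⁻¹)
    Q → E (k = 3.90 × 10⁻⁹ s⁻¹)

Each turn of the main step spends one D, and its Z ties up a second as L. Red at 50.0 h still has 69.8% of its Q, with D down to 0.215% of its charge, and its G of 15.8% stands near the ceiling of 15.0%. The same run without the wearing away of D reaches 84.4%. A neighbour of red with D cut to 0.060 M has a ceiling of 6.00%, and its computed G is 6.52%.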